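The tetrahydrofuran ring (O1, C2–C5) is disconnected at O1–C2 and C2–C3, so that C2 enters as an aldehyde carbon. The feature exploited is that only the cis C4-methyl/C5-aryl pair opposes thermodynamics. The C3 substituent is trans to the C4 methyl and the C2 aryl is trans to C3, so both centres may be set under equilibration. An Evans syn aldol fixes C4 and C5. One Lewis-acid operation then unites the syn triethylsilyl ether of a 1-(tosyloxyaryl)-4-methoxy-2-methylbut-3-en-1-ol with 4-benzyloxy-3,5-dimethoxybenzaldehyde. It forms both bonds, the ring, C2 and C3, and leaves a C3 formyl group as the latent methyl.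

Key step: step 8

Remark: the methoxymethylene Wittig product is expected as an E/Z mixture and is used as such (E isomer drawn), since both isomers give the same cation; all tetrahydrofurans are numbered O1, C2 (aryl from the benzyl-protected aldehyde), C3, C4, C5 (aryl from the aldol).

Step 1
Reactants: 1 syringaldehyde; 2 tosyl chloride
Product: 3 4-formyl-2,6-dimethoxyphenyl 4-methylbenzenesulfonate (O-tosylsyringaldehyde)
Conditions: TsCl, Et3N, DMAP (cat.), CH2Cl2, 0 °C → rt
Reagents that add atoms: tosyl chloride 2, Cc1ccc(cc1)S(=O)(=O)Cl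
Why: O-Sulfonylation of a phenol with a sulfonyl chloride and an amine base is routine even for this flanked phenol, and the tosylate should both outlast the boron, aluminium, ylide and hydride reagents ahead and make this ring a poor cation stabiliser.

Step 2
Reactants: 4 (R)-4-benzyl-3-propionyloxazolidin-2-one; 3 O-tosylsyringaldehyde
Product: 7 (R)-4-benzyl-3-[(2R,3R)-3-(3,5-dimethoxy-4-tosyloxyphenyl)-3-hydroxy-2-methylpropanoyl]oxazolidin-2-one, via Z-dibutylboron enolate 5 (not isolated), via dibutylboron aldolate 6 (not isolated)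
Conditions: n-Bu2BOTf (1.1 equiv), Et3N (1.3 equiv), CH2Cl2, 0 °C; 3, −78 → 0 °C; pH 7 buffer (NaH2PO4/Na2HPO4), MeOH, 30% H2O2, 0 °C
Reagents that add atoms: none
Why: Evans syn aldol reaction: the Z-boron enolate 5 should react through a closed Zimmerman–Traxler chair in which the (R)-benzyl group of the auxiliary shields one enolate face, which sets the (2R,3R)-syn pair that becomes C4 and C5.

Step 3
Reactants: 7 syn aldol imide
Product: 8 (2R,3R)-3-(3,5-dimethoxy-4-tosyloxyphenyl)-3-hydroxy-N-methoxy-N,2-dimethylpropanamide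
Conditions: MeONHMe·HCl (3 equiv), AlMe3 (3 equiv), CH2Cl2, −10 °C → rt; aq potassium sodium tartrate
Reagents that add atoms: N,O-dimethylhydroxylamine hydrochloride, CNOC.Cl
Why: Weinreb transamidation with the aluminium amide is run on the free β-hydroxy imide, because the aluminium alkoxide formed there guides the amide to the exocyclic carbonyl, whereas O-silylated adducts tend to suffer opening of the oxazolidinone ring; no stereocentre is touched.

Step 4
Reactants: 8 β-hydroxy Weinreb amide
Product: 9 (2R,3R)-3-(3,5-dimethoxy-4-tosyloxyphenyl)-N-methoxy-N,2-dimethyl-3-(triethylsilyloxy)propanamide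
Conditions: Et3SiCl, imidazole, DMF, 0 °C → rt
Reagents that add atoms: chlorotriethylsilane, CC[Si](Cl)(CC)CC
Why: Silylation of a secondary alcohol with a chlorosilane and imidazole is routine, and triethylsilyl is chosen because it should survive hydride, ylide and chromatography while leaving the oxygen nucleophilic enough for step 8.

Step 5
Reactants: 9 silylated Weinreb amide
Product: 11 (2R,3R)-3-(3,5-dimethoxy-4-tosyloxyphenyl)-2-methyl-3-(triethylsilyloxy)propanal, via aluminium hemiaminal chelate 10 (not isolated)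
Conditions: i-Bu2AlH (1.5 equiv), THF, −78 °C; aq potassium sodium tartrate
Reagents that add atoms: none
Why: Weinreb amide reduction: the chelated tetrahedral intermediate 10 should persist at −78 °C and release the aldehyde only on work-up, so that over-reduction is excluded and the α-stereocentre never meets base.

Step 6
Reactants: 11 α-methyl-β-silyloxy aldehyde; 12 (methoxymethyl)triphenylphosphonium chloride
Product: 14 triethylsilyl ether of syn-(1R,2S)-1-(3,5-dimethoxy-4-tosyloxyphenyl)-4-methoxy-2-methylbut-3-en-1-ol, via methoxymethylenetriphenylphosphorane 13 (not isolated)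
Conditions: 12 (2.0 equiv), NaN(SiMe3)2 (1.9 equiv), THF, 0 °C; then 11, −78 → 0 °C
Reagents that add atoms: (methoxymethyl)triphenylphosphonium chloride 12, COC[P+](c1ccccc1)(c2ccccc2)c3ccccc3.[Cl-]
Why: Wittig methoxymethylenation with ylide 13, made with a slight deficit of base and met by the aldehyde at −78 °C so that addition outruns enolisation of the α-stereocentre; the alkene geometry is of no consequence.

Step 7
Reactants: 1 syringaldehyde
Product: 15 4-benzyloxy-3,5-dimethoxybenzaldehyde
Conditions: BnBr, K2CO3, DMF, rt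
Reagents that add atoms: benzyl bromide, BrCc1ccccc1
Why: Williamson ether synthesis on the phenolate; the benzyl ether keeps this ring electron-rich and is removable under neutral conditions at the end.

Step 8
Reactants: 14 syn silyl ether/enol ether; 15 4-benzyloxy-3,5-dimethoxybenzaldehyde
Product: 18 (2S,3S,4S,5R)-2-(4-benzyloxy-3,5-dimethoxyphenyl)-5-(3,5-dimethoxy-4-tosyloxyphenyl)-4-methyltetrahydrofuran-3-carbaldehyde, via E-oxocarbenium triflate 16 (not isolated), via cyclised methoxycarbenium triflate 17 (not isolated)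
Conditions: 15 (1.2 equiv), Me3SiOTf (1.2 equiv), 2,6-di-tert-butyl-4-methylpyridine (0.2 equiv), 4 Å MS, CH2Cl2, −78 → −20 °C; aq NaHCO3
Reagents that add atoms: water, O
Why: Me3SiOTf activates aldehyde 15, the silyl ether oxygen of 14 adds to it and the two silyl groups leave together as a disiloxane, giving oxocarbenium ion 16 (bond O1–C2), whose carbon is then attacked by the nucleophilic β-carbon of the enol ether (bond C2–C3) to leave the exocyclic methoxycarbenium ion 17, which water converts into the formyl group on quenching. The closest known reaction types are the Lewis-acid rearrangement of cyclic vinyl acetals and the condensation of 4-hydroxy-1-alkenyl carbamates with aldehydes, both of which give tetrahydrofuran-3-carbaldehydes through the same kind of ion, together with the Mukaiyama aldol–Prins capture of oxocarbenium ions by enol ethers. The tetrahydrofuran ring closes in a 5-(enolexo)-endo-trig mode, which is routine for oxocarbenium electrophiles, and the polarisation of the enol ether makes C3 rather than the methoxy-bearing carbon the nucleophile, so that neither a six-membered Prins ring nor a 2-oxonia-Cope shift should compete. C2 is controlled first by closure of the E-configured ion 16 through an envelope with both aryl groups pseudoequatorial (2,5-cis) and then by thermodynamics, since the benzyloxy ring stabilises 16 enough for the closure to be reversible, so that the C2 aryl group should settle trans to the C3 substituent. C3 is controlled by approach anti to the C4 methyl group and, as a safeguard, by its acidity next to the cationic or formyl carbon, which lets it relax to the position trans to both neighbours. The step therefore needs diastereoselectivity at C2 and C3 with C4 and C5 untouched, plus ionisation at one benzylic carbon only, and the substrate secures this through the tosyloxy ring, which destabilises a C5 cation so that C5–O1 stays intact, and through the silyl cap, which stops O1 from closing on the enol ether ahead of acetal formation.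

Step 9
Reactants: 18 tetrahydrofuran-3-carbaldehyde
Product: 19 [(2S,3R,4S,5R)-2-(4-benzyloxy-3,5-dimethoxyphenyl)-5-(3,5-dimethoxy-4-tosyloxyphenyl)-4-methyltetrahydrofuran-3-yl]methanol
Conditions: DBU (0.2 equiv), CH2Cl2, rt, 30 min; then MeOH, NaBH4, 0 °C
Reagents that add atoms: none
Why: Base-catalysed enolisation should funnel any material closed with the opposite sense at C3 into the isomer trans to both neighbours (ring opening by E1cB is the reverse of a 5-endo-trig closure and has poor orbital overlap), after which chemoselective NaBH4 reduction of the aldehyde freezes C3.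

Step 10
Reactants: 19 primary alcohol
Product: 20 [(2S,3R,4S,5R)-2-(4-benzyloxy-3,5-dimethoxyphenyl)-5-(3,5-dimethoxy-4-tosyloxyphenyl)-4-methyltetrahydrofuran-3-yl]methyl methanesulfonate
Conditions: MsCl, Et3N, CH2Cl2, 0 °C
Reagents that add atoms: methanesulfonyl chloride, CS(=O)(=O)Cl
Why: Mesylation of a primary alcohol is routine and touches no stereocentre.

Step 11
Reactants: 20 primary mesylate
Product: 21 (2S,3S,4S,5R)-2-(4-benzyloxy-3,5-dimethoxyphenyl)-5-(3,5-dimethoxy-4-tosyloxyphenyl)-3,4-dimethyltetrahydrofuran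
Conditions: LiEt3BH (3 equiv), THF, 0 °C → rt; aq NH4Cl
Reagents that add atoms: none
Why: SN2 displacement of a primary sulfonate by LiEt3BH, the most nucleophilic of the common hydrides, should cope with the β-branching and touches no stereocentre, and any S–O cleavage of the aryl tosylate would only anticipate step 12.

Step 12
Reactants: 21 doubly protected lignan
Product: 22 (2S,3S,4S,5R)-2-(4-benzyloxy-3,5-dimethoxyphenyl)-5-(4-hydroxy-3,5-dimethoxyphenyl)-3,4-dimethyltetrahydrofuran
Conditions: Mg turnings (10 equiv), MeOH–THF, rt, sonication; aq NH4Cl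
Reagents that add atoms: none
Why: Single-electron reductive S–O cleavage of an aryl tosylate by Mg in MeOH works at room temperature, which avoids the hot hydroxide that could open the newly freed p-hydroxybenzyl ether through a quinone methide and erode C5.

Step 13
Reactants: 22 monobenzyl ether
Product: 23 (2S,3S,4S,5R)-2,5-bis(4-hydroxy-3,5-dimethoxyphenyl)-3,4-dimethyltetrahydrofuran (target)
Conditions: H2 (1 atm), 10% Pd/C, EtOAc–MeOH, rt
Reagents that add atoms: none
Why: Catalytic hydrogenolysis of an aryl benzyl ether is much faster than that of the ring benzylic C–O bonds, and the neutral medium should leave all four stereocentres as set.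

Compound list
1 | syringaldehyde | COc1cc(C=O)cc(OC)c1O | starting material
2 | tosyl chloride | Cc1ccc(cc1)S(=O)(=O)Cl | starting material
3 | 4-formyl-2,6-dimethoxyphenyl 4-methylbenzenesulfonate | COc1cc(C=O)cc(OC)c1OS(=O)(=O)c2ccc(C)cc2 | intermediate
4 | (R)-4-benzyl-3-propionyloxazolidin-2-one | CCC(=O)N1[C@H](Cc2ccccc2)COC1=O | starting material
5 | Z-dibutylboron enolate of 4 | C/C=C(\OB(CCCC)CCCC)N1[C@H](Cc2ccccc2)COC1=O | intermediate
6 | dibutylboron aldolate of 7 | CCCCB(CCCC)O[C@@H](c1cc(OC)c(OS(=O)(=O)c2ccc(C)cc2)c(OC)c1)[C@@H](C)C(=O)N3[C@H](Cc4ccccc4)COC3=O | intermediate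
7 | (R)-4-benzyl-3-[(2R,3R)-3-(3,5-dimethoxy-4-tosyloxyphenyl)-3-hydroxy-2-methylpropanoyl]oxazolidin-2-one | O[C@@H](c1cc(OC)c(OS(=O)(=O)c2ccc(C)cc2)c(OC)c1)[C@@H](C)C(=O)N3[C@H](Cc4ccccc4)COC3=O | intermediate
8 | (2R,3R)-3-(3,5-dimethoxy-4-tosyloxyphenyl)-3-hydroxy-N-methoxy-N,2-dimethylpropanamide | O[C@@H](c1cc(OC)c(OS(=O)(=O)c2ccc(C)cc2)c(OC)c1)[C@@H](C)C(=O)N(C)OC | intermediate
9 | O-triethylsilyl ether of 8 | CC[Si](CC)(CC)O[C@@H](c1cc(OC)c(OS(=O)(=O)c2ccc(C)cc2)c(OC)c1)[C@@H](C)C(=O)N(C)OC | intermediate
10 | diisobutylaluminium hemiaminal chelate from 9 (hemiaminal carbon undefined) | CC[Si](CC)(CC)O[C@@H](c1cc(OC)c(OS(=O)(=O)c2ccc(C)cc2)c(OC)c1)[C@@H](C)C(O[Al](CC(C)C)CC(C)C)N(C)OC | intermediate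
11 | (2R,3R)-3-(3,5-dimethoxy-4-tosyloxyphenyl)-2-methyl-3-(triethylsilyloxy)propanal | CC[Si](CC)(CC)O[C@@H](c1cc(OC)c(OS(=O)(=O)c2ccc(C)cc2)c(OC)c1)[C@@H](C)C=O | intermediate
12 | (methoxymethyl)triphenylphosphonium chloride | COC[P+](c1ccccc1)(c2ccccc2)c3ccccc3.[Cl-] | starting material
13 | methoxymethylenetriphenylphosphorane | COC=P(c1ccccc1)(c2ccccc2)c3ccccc3 | intermediate
14 | triethylsilyl ether of syn-(1R,2S)-1-(3,5-dimethoxy-4-tosyloxyphenyl)-4-methoxy-2-methylbut-3-en-1-ol (E/Z mixture, E drawn) | CC[Si](CC)(CC)O[C@@H](c1cc(OC)c(OS(=O)(=O)c2ccc(C)cc2)c(OC)c1)[C@@H](C)/C=C/OC | intermediate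
15 | 4-benzyloxy-3,5-dimethoxybenzaldehyde | COc1cc(C=O)cc(OC)c1OCc2ccccc2 | intermediate
16 | E-oxocarbenium triflate (O1=C2 formed, enol ether still open) | COc1cc(/C=[O+]/[C@@H](c2cc(OC)c(OS(=O)(=O)c3ccc(C)cc3)c(OC)c2)[C@@H](C)/C=C/OC)cc(OC)c1OCc4ccccc4.[O-]S(=O)(=O)C(F)(F)F | intermediate
17 | cyclised exocyclic methoxycarbenium triflate | COc1cc([C@H]2O[C@@H](c3cc(OC)c(OS(=O)(=O)c4ccc(C)cc4)c(OC)c3)[C@@H](C)[C@@H]2C=[O+]C)cc(OC)c1OCc5ccccc5.[O-]S(=O)(=O)C(F)(F)F | intermediate
18 | (2S,3S,4S,5R)-2-(4-benzyloxy-3,5-dimethoxyphenyl)-5-(3,5-dimethoxy-4-tosyloxyphenyl)-4-methyltetrahydrofuran-3-carbaldehyde | COc1cc([C@H]2O[C@@H](c3cc(OC)c(OS(=O)(=O)c4ccc(C)cc4)c(OC)c3)[C@@H](C)[C@@H]2C=O)cc(OC)c1OCc5ccccc5 | intermediate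
19 | (2S,3R,4S,5R)-3-hydroxymethyl analogue of 18 | COc1cc([C@H]2O[C@@H](c3cc(OC)c(OS(=O)(=O)c4ccc(C)cc4)c(OC)c3)[C@@H](C)[C@@H]2CO)cc(OC)c1OCc5ccccc5 | intermediate
20 | methanesulfonate of 19 | COc1cc([C@H]2O[C@@H](c3cc(OC)c(OS(=O)(=O)c4ccc(C)cc4)c(OC)c3)[C@@H](C)[C@@H]2COS(C)(=O)=O)cc(OC)c1OCc5ccccc5 | intermediate
21 | (2S,3S,4S,5R)-2-(4-benzyloxy-3,5-dimethoxyphenyl)-5-(3,5-dimethoxy-4-tosyloxyphenyl)-3,4-dimethyltetrahydrofuran | COc1cc([C@H]2O[C@@H](c3cc(OC)c(OS(=O)(=O)c4ccc(C)cc4)c(OC)c3)[C@@H](C)[C@@H]2C)cc(OC)c1OCc5ccccc5 | intermediate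
22 | (2S,3S,4S,5R)-2-(4-benzyloxy-3,5-dimethoxyphenyl)-5-(4-hydroxy-3,5-dimethoxyphenyl)-3,4-dimethyltetrahydrofuran | COc1cc([C@H]2O[C@@H](c3cc(OC)c(O)c(OC)c3)[C@@H](C)[C@@H]2C)cc(OC)c1OCc4ccccc4 | intermediate
23 | (2S,3S,4S,5R)-2,5-bis(4-hydroxy-3,5-dimethoxyphenyl)-3,4-dimethyltetrahydrofuran | COc1cc([C@H]2O[C@@H](c3cc(OC)c(O)c(OC)c3)[C@@H](C)[C@@H]2C)cc(OC)c1O | target

Total step count: 13. Longest linear sequence: 12 steps (steps 1–6 and 8–13); step 7 is a one-step side branch.

Steps most likely to fail

1. Step 8.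
- **What may go wrong.** The enol ether may attack the activated aldehyde before O1 does. That manifold should still converge, because the resulting C2 silyloxy group sits on the electron-rich ring and can ionise towards O1. Adventitious acid may close O1 onto the protonated enol ether. The enol ether may oligomerise on the methoxycarbenium ion, or equilibration at C2 may stop short.
- **Fallback.** C2 is brought in as an aryl nucleophile on a lactone, followed by ionic hydrogenation. The fallback sets out from 14 and comes back at 21, so that steps 8 to 11 are bypassed.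
- Aqueous HCl in THF removes the silyl group and hydrolyses the enol ether to the lactol (4S,5R)-5-(3,5-dimethoxy-4-tosyloxyphenyl)-4-methyltetrahydrofuran-2-ol F1.
- TEMPO/PhI(OAc)2 oxidises it to the cis-4-methyl-5-aryl-γ-butyrolactone F2.
- LiN(SiMe3)2 in THF at −78 °C gives the lithium enolate F3, which MeI methylates on the face away from the C4 methyl group to give the (3S,4S,5R)-3,4-dimethyl lactone F4.
- Commercial 4-bromo-2,6-dimethoxyphenol is benzylated (BnBr, K2CO3) to 2-benzyloxy-5-bromo-1,3-dimethoxybenzene F5. n-BuLi at −78 °C converts it into the aryllithium F6, and addition to F4 gives the cyclic hemiketal F7.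
- BF3·OEt2 ionises F7 to the cyclic oxocarbenium ion F8. Et3SiH delivers hydride to the face opposite the C4 methyl and C5 aryl groups, which should give 21.

2. Step 6.
- **What may go wrong.** The basic ylide may enolise the aldehyde, which erodes the C4 centre, or may trigger β-elimination of the silyloxy group. Conversion may also be poor.
- **Fallback.** A two-stage Horner–Wittig olefination separates C–C bond formation from alkene formation. It sets out from 11 and comes back at 14.
- (Methoxymethyl)diphenylphosphine oxide is deprotonated with LiN(i-Pr)2 in THF at −78 °C to the lithiated phosphine oxide F9, a small and highly nucleophilic carbanion that should add to 11 within minutes at that temperature.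
- The β-hydroxyphosphine oxide F10 is isolated as a diastereomer mixture.
- KH in THF then induces syn elimination of diphenylphosphinate at a stage where no epimerisable aldehyde remains, giving 14 as an E/Z mixture.

3. Step 11.
- **What may go wrong.** Displacement at the β-branched primary carbon may be slow. Hydride may instead attack the sulfur of the mesylate, which returns the alcohol, or consume the aryl sulfonate unevenly.
- **Fallback.** A radical reduction replaces the polar one. It sets out from 19 and comes back at 21.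
- I2, PPh3 and imidazole in CH2Cl2 (Appel-type iodination) convert the alcohol into the (2S,3S,4S,5R)-3-(iodomethyl)tetrahydrofuran F11.
- n-Bu3SnH with AIBN in toluene at 80 °C, run concentrated so that hydrogen transfer outruns any ring fragmentation, replaces iodine by hydrogen.

Further compounds
F1 | step 8 | (4S,5R)-5-(3,5-dimethoxy-4-tosyloxyphenyl)-4-methyltetrahydrofuran-2-ol (anomer mixture) | O1[C@@H](c2cc(OC)c(OS(=O)(=O)c3ccc(C)cc3)c(OC)c2)[C@@H](C)CC1O
F2 | step 8 | (4S,5R)-5-(3,5-dimethoxy-4-tosyloxyphenyl)-4-methyldihydrofuran-2(3H)-one | O1[C@@H](c2cc(OC)c(OS(=O)(=O)c3ccc(C)cc3)c(OC)c2)[C@@H](C)CC1=O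
F3 | step 8 | lithium enolate of F2 | O1[C@@H](c2cc(OC)c(OS(=O)(=O)c3ccc(C)cc3)c(OC)c2)[C@@H](C)C=C1O[Li]
F4 | step 8 | (3S,4S,5R)-5-(3,5-dimethoxy-4-tosyloxyphenyl)-3,4-dimethyldihydrofuran-2(3H)-one | O1[C@@H](c2cc(OC)c(OS(=O)(=O)c3ccc(C)cc3)c(OC)c2)[C@@H](C)[C@H](C)C1=O
F5 | step 8 | 2-benzyloxy-5-bromo-1,3-dimethoxybenzene | COc1cc(Br)cc(OC)c1OCc2ccccc2
F6 | step 8 | (4-benzyloxy-3,5-dimethoxyphenyl)lithium | COc1cc([Li])cc(OC)c1OCc2ccccc2
F7 | step 8 | (3S,4S,5R)-2-(4-benzyloxy-3,5-dimethoxyphenyl)-5-(3,5-dimethoxy-4-tosyloxyphenyl)-3,4-dimethyltetrahydrofuran-2-ol (anomer mixture) | O1[C@@H](c2cc(OC)c(OS(=O)(=O)c3ccc(C)cc3)c(OC)c2)[C@@H](C)[C@H](C)C1(O)c4cc(OC)c(OCc5ccccc5)c(OC)c4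
F8 | step 8 | cyclic 2-aryl oxocarbenium hydroxytrifluoroborate from F7 | C1(=[O+][C@@H](c2cc(OC)c(OS(=O)(=O)c3ccc(C)cc3)c(OC)c2)[C@@H](C)[C@@H]1C)c4cc(OC)c(OCc5ccccc5)c(OC)c4.O[B-](F)(F)F
F9 | step 6 | lithiated (methoxymethyl)diphenylphosphine oxide | [Li]C(OC)P(=O)(c1ccccc1)c2ccccc2
F10 | step 6 | β-hydroxyphosphine oxide adduct of 11 (two new centres undefined) | CC[Si](CC)(CC)O[C@@H](c1cc(OC)c(OS(=O)(=O)c2ccc(C)cc2)c(OC)c1)[C@@H](C)C(O)C(OC)P(=O)(c3ccccc3)c4ccccc4
F11 | step 11 | (2S,3S,4S,5R)-2-(4-benzyloxy-3,5-dimethoxyphenyl)-5-(3,5-dimethoxy-4-tosyloxyphenyl)-3-(iodomethyl)-4-methyltetrahydrofuran | COc1cc([C@H]2O[C@@H](c3cc(OC)c(OS(=O)(=O)c4ccc(C)cc4)c(OC)c3)[C@@H](C)[C@@H]2CI)cc(OC)c1OCc5ccccc5
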